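A falling Q reading invites a first-order rate constant, but Q is a solid. Alpha loses 0.00544 M s⁻¹ up to its first reading and zeta 0.00550 M s⁻¹, which looks like a zero-order supply at these two charges.

| flask | Q | remark | time |
|---|---|---|---|
| alpha | 0.40 M | the very flask that is asked about, followed so far |  |
| zeta | 0.27 M | run made earlier |  |
| flask | 0.40 M |  | 6.0 min |

alpha run (percent of the Q charged)

| time / s | D / % | Q / % |
|---|---|---|
| 20.0 | 6.1 | 72.8 |
| 40.0 | 12.2 | 45.9 |
| 60.0 | 15.3 | 28.0 |
| 120 | 10.4 | 0.3 |

zeta run (percent of the Q charged)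

| time / min | D / % | Q / % |
|---|---|---|
| 0.333 | 10.4 | 59.3 |
| 1.00 | 22.4 | 0.7 |
| 2.50 | 6.8 | 0.3 |
| 6.00 | 2.9 | 0 |

(readings scatter by 1 percentage point)

- solid, in amounts per volume of the solution: Q
- at the start none of Q is in solution

- the best time, 6.0 min at the latest, for D
- the amount of D, in percent of the Q charged, at that time

In zeta, D reads highest at 1.00 min, the first reading with Q down to 0.7 %, so the time worth reckoning is when the solid runs out.

Two extreme alpha flasks can be solved in the head. At the first rate throughout, the solid lasts 1.23 min. At the slower rate read between 40.0 s and 60.0 s, 0.00358 M s⁻¹, it lasts 1.86 min. The alpha readings start at the one rate and slow to the other, so the real flask should lie between. This reckoning takes the midpoint, the run-out time t_r = 1.54 min, as the peak of D.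

The forecast gives 16 % at 1.2 min, earlier than t_r, on its own ground that “successive 20 s gains of 6.1 and 3.1 points suggest a gain near zero”.

The flask gives 17.2 % at 1.44 min, inside the bracket.

    E ⇌ D (K = 1.80, k = 0.0560 s⁻¹)
    E ⇌ L (K = 23.0, k = 0.0280 s⁻¹)
    D → X (k = 4.40 × 10⁻⁵ s⁻¹)
    Q ⇌ E, rate k4*(cs4 - [E]) while solid is left; crystals form when [E] > cs4 (solubility = 0.200 M, k = 0.0340 s⁻¹)
    D ⇌ Z (K = 9.60, k = 0.0330 s⁻¹)

In this flask Q stood at 0 % at 1.44 min, the best time, with E still at 18.0 % beside D at 17.2 %. D then fell to 5.26 % by 3.00 min while Z rose from 28.5 % to 44.8 %.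

With 1.6 M of Q, t_r scales to 6.18 min, later than 6.0 min, so that flask should still hold solid and have its D highest at the end. It ends with Q at 8.17 %, and its best D, 6.97 %, is its final 6.97 %.

The readings come from a simulation for substances that don't exist; noise was put on by code.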